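**Plan**

1. Carotenoid numbering: ring C2(isopropenyl)–C3–C4–C5(CH3,OH)–C6, chain C7…C15–C15'…C1'. The retrosynthesis cuts the C15'–C14' sp2–sp2 bond first (C21 bromide + C18 alkyne + one methyl), then C14–C15, C10–C11, C10'–C11' and C6'–C7' by the same alkyne-methylmetalation/cross-coupling logic, then C8–C9 and C7=C8 back to a ring aldehyde, and last the ring bond C5–C6 (aldol) and the ring C=C of (S)-limonene.
2. Forward: the cyclopentane ring is made first (ozonolysis of limonene, 5-enolexo aldol); the left chain grows outward from the ring (C7 to C15'), the right chain grows from 6-methylhept-5-en-1-yne toward the centre (C5' to C14'), and the two halves are joined last.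
3. Enabling feature: the trisubstituted C13'(CH3)=C14'H alkene sits directly beside the unsubstituted E-C15=C15' unit, with methyl on the distal carbon and hydrogen on the bond-forming carbon. This is the signature of syn-methylmetalation of a terminal alkyne C13'≡C14'–H, so the junction bond, the C13' methyl branch and the 13'E geometry can be made in one pot from a C18 tetraenyne.
4. Stereochemistry: C2 is bought with (S)-limonene; C5 and C6 are set together in the aldol by substrate control (matched D-proline). Every trisubstituted E-alkene comes from syn-carboalumination; the disubstituted E-alkenes come from Takai olefination and from E-haloalkene building blocks coupled with retention.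
5. Helpers: alkyne C–SiMe3 caps (removed with K2CO3/MeOH); the tertiary hydroxyl rides through the organoaluminium steps as a transient O–AlMe2 alkoxide, released on aqueous work-up.

Key step: step 15

Remark: the SMILES is read as the (2S,5S,6R) ring [(1S,2R,3S) in cyclopentanol numbering; isopropenyl trans to the polyene, polyene cis to OH] with all chain double bonds E; (E)-1-bromo-2-iodoethene and the silylated bromoenyne are assumed not to be purchasable and are made in steps 1 and 2.

**Route**

Step 1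
Reactants: 1 acetylene
Product: 2 (E)-1-bromo-2-iodoethene
Conditions: IBr, 48% aq. HBr, 0 °C, acetylene bubbled through
Reagents that add atoms: iodine monobromide, IBr
Why: electrophilic anti-addition of IBr to the alkyne (iodonium opened by bromide) should give the E-dihaloethene.

Step 2
Reactants: 2 (E)-1-bromo-2-iodoethene; 3 ethynyltrimethylsilane
Product: 5 [(3E)-4-bromobut-3-en-1-yn-1-yl]trimethylsilane, via [(trimethylsilyl)ethynyl]zinc bromide 4 (not isolated)
Conditions: 3, n-BuLi, THF, −78 °C; ZnBr2, 0 °C; then 2, Pd(PPh3)4 (3 mol%), 0 °C → rt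
Reagents that add atoms: none
Why: Negishi alkynyl–alkenyl coupling, in which zerovalent palladium inserts into C–I far faster than into C–Br and the E geometry is retained.

Step 3
Reactants: 6 5-bromo-2-methylpent-2-ene
Product: 7 6-methylhept-5-en-1-yne
Conditions: LiC≡CH·H2NCH2CH2NH2 (1.2 equiv), DMSO, 10 °C → rt
Reagents that add atoms: lithium acetylide (ethylenediamine complex), [Li]C#C
Why: SN2 alkylation of an acetylide by a primary bromide in a dipolar aprotic solvent.

Step 4
Reactants: 7 6-methylhept-5-en-1-yne; 5 [(3E)-4-bromobut-3-en-1-yn-1-yl]trimethylsilane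
Product: 9 trimethyl[(3E,5E)-6,10-dimethylundeca-3,5,9-trien-1-yn-1-yl]silane, via alkenylalane 8 (not isolated)
Conditions: Me3Al (2 equiv), Cp2ZrCl2 (0.5 equiv), CH2Cl2, 0 °C → rt; evaporate; then 5, Pd2(dba)3 (2.5 mol%), P(2-furyl)3 (10 mol%), ZnCl2 (30 mol%), THF, rt
Reagents that add atoms: trimethylaluminium, C[Al](C)C
Why: zirconium-catalysed syn-methylalumination of the terminal alkyne (Negishi carboalumination; methyl to the internal carbon, aluminium to the terminal carbon) followed by palladium-catalysed alkenyl–alkenyl Negishi coupling with retention sets the 5'E trisubstituted alkene and carries over the E-bromoalkene geometry.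

Step 5
Reactants: 9 trimethyl[(3E,5E)-6,10-dimethylundeca-3,5,9-trien-1-yn-1-yl]silane
Product: 10 (3E,5E)-6,10-dimethylundeca-3,5,9-trien-1-yne
Conditions: K2CO3 (cat.), MeOH, rt
Reagents that add atoms: none
Why: base-catalysed methanolysis of the C(sp)–Si bond (protodesilylation) leaves the alkenes untouched.

Step 6
Reactants: 10 (3E,5E)-6,10-dimethylundeca-3,5,9-trien-1-yne; 5 [(3E)-4-bromobut-3-en-1-yn-1-yl]trimethylsilane
Product: 12 trimethyl[(3E,5E,7E,9E)-6,10,14-trimethylpentadeca-3,5,7,9,13-pentaen-1-yn-1-yl]silane, via alkenylalane 11 (not isolated)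
Conditions: Me3Al (2 equiv), Cp2ZrCl2 (1 equiv), ClCH2CH2Cl, rt; evaporate; then 5, Pd2(dba)3 (2.5 mol%), P(2-furyl)3 (10 mol%), ZnCl2 (30 mol%), THF, rt, dark
Reagents that add atoms: trimethylaluminium, C[Al](C)C
Why: second round of syn-methylalumination and Negishi alkenyl–alkenyl coupling, the conjugated alkenes being inert to Me3Al/Cp2ZrCl2, sets the 9'E alkene.

Step 7
Reactants: 12 trimethyl[(3E,5E,7E,9E)-6,10,14-trimethylpentadeca-3,5,7,9,13-pentaen-1-yn-1-yl]silane
Product: 13 (3E,5E,7E,9E)-6,10,14-trimethylpentadeca-3,5,7,9,13-pentaen-1-yne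
Conditions: K2CO3 (cat.), MeOH/THF, rt, dark
Reagents that add atoms: none
Why: protodesilylation of the alkynylsilane under mild base, as in step 5.

Step 8
Reactants: 14 (S)-(−)-limonene
Product: 16 (3S)-6-oxo-3-(prop-1-en-2-yl)heptanal, via ozonide 15 (not isolated)
Conditions: O3 (1.0 equiv), CH2Cl2, −78 °C; then Me2S, −78 °C → rt
Reagents that add atoms: ozone, [O-][O+]=O
Why: ozonolysis with reductive work-up, in which the electron-richer trisubstituted ring alkene reacts before the 1,1-disubstituted isopropenyl group with one equivalent of ozone; the stereocentre is untouched.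

Step 9
Reactants: 16 (3S)-6-oxo-3-(prop-1-en-2-yl)heptanal
Product: 17 (1R,2S,5S)-2-hydroxy-2-methyl-5-(prop-1-en-2-yl)cyclopentane-1-carbaldehyde
Conditions: D-proline (20 mol%), DMF, 0 °C → rt
Reagents that add atoms: none
Why: enamine-mediated 5-enolexo intramolecular aldol in which the aldehyde enamine adds to the ketone trans to the isopropenyl-bearing stereocentre (substrate control, reinforced by the matched D-proline) while the carboxylic acid holds the ketone oxygen syn to the enamine carbon, so C6 (CHO trans to isopropenyl) and C5 (OH cis to CHO) should arise together; this all-trans, internally hydrogen-bonded isomer is also the thermodynamic one.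

Step 10
Reactants: 17 (1R,2S,5S)-2-hydroxy-2-methyl-5-(prop-1-en-2-yl)cyclopentane-1-carbaldehyde
Product: 18 (1S,2S,3S)-2-[(E)-2-iodoethenyl]-1-methyl-3-(prop-1-en-2-yl)cyclopentan-1-ol
Conditions: CrCl2 (6 equiv), CHI3 (2 equiv), THF, 0 °C → rt
Reagents that add atoms: iodoform, IC(I)I
Why: Takai olefination, in which the geminal dichromium species adds to the aldehyde and eliminates to the E-vinyl iodide under non-basic conditions that tolerate the free β-hydroxyl and should not epimerise C6.

Step 11
Reactants: 18 (1S,2S,3S)-2-[(E)-2-iodoethenyl]-1-methyl-3-(prop-1-en-2-yl)cyclopentan-1-ol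
Product: 19 (1S,2R,3S)-2-[(1E)-but-1-en-3-yn-1-yl]-1-methyl-3-(prop-1-en-2-yl)cyclopentan-1-ol
Conditions: HC≡CMgBr (3 equiv), ZnBr2 (3 equiv), THF, 0 °C; then 18, Pd(PPh3)4 (5 mol%), rt
Reagents that add atoms: ethynylmagnesium bromide (used as ethynylzinc bromide made in the flask), C#C[Mg]Br
Why: Negishi coupling of ethynylzinc bromide with the alkenyl iodide gives the terminal enyne directly with retention of the E geometry.

Step 12
Reactants: 19 (1S,2R,3S)-2-[(1E)-but-1-en-3-yn-1-yl]-1-methyl-3-(prop-1-en-2-yl)cyclopentan-1-ol; 5 [(3E)-4-bromobut-3-en-1-yn-1-yl]trimethylsilane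
Product: 21 (1S,2R,3S)-1-methyl-2-[(1E,3E,5E)-3-methyl-8-(trimethylsilyl)octa-1,3,5-trien-7-yn-1-yl]-3-(prop-1-en-2-yl)cyclopentan-1-ol, via bis-aluminium species 20 (not isolated)
Conditions: Me3Al (3 equiv), Cp2ZrCl2 (1 equiv), CH2Cl2, 0 °C → rt; evaporate; then 5, Pd2(dba)3 (2.5 mol%), P(2-furyl)3 (10 mol%), ZnCl2 (30 mol%), THF, rt; aq. NaHCO3
Reagents that add atoms: trimethylaluminium, C[Al](C)C
Why: syn-methylalumination and Negishi alkenyl–alkenyl coupling as in step 4, the first equivalent of Me3Al converting the hydroxyl into its O–AlMe2 alkoxide (returned on work-up) and the isopropenyl group being inert, sets the 9E alkene.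

Step 13
Reactants: 21 (1S,2R,3S)-1-methyl-2-[(1E,3E,5E)-3-methyl-8-(trimethylsilyl)octa-1,3,5-trien-7-yn-1-yl]-3-(prop-1-en-2-yl)cyclopentan-1-ol
Product: 22 (1S,2R,3S)-1-methyl-2-[(1E,3E,5E)-3-methylocta-1,3,5-trien-7-yn-1-yl]-3-(prop-1-en-2-yl)cyclopentan-1-ol
Conditions: K2CO3 (cat.), MeOH, rt, dark
Reagents that add atoms: none
Why: protodesilylation of the alkynylsilane; the tertiary alcohol and the triene are stable to mild carbonate.

Step 14
Reactants: 22 (1S,2R,3S)-1-methyl-2-[(1E,3E,5E)-3-methylocta-1,3,5-trien-7-yn-1-yl]-3-(prop-1-en-2-yl)cyclopentan-1-ol; 2 (E)-1-bromo-2-iodoethene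
Product: 24 (1S,2R,3S)-2-[(1E,3E,5E,7E,9E)-10-bromo-3,7-dimethyldeca-1,3,5,7,9-pentaen-1-yl]-1-methyl-3-(prop-1-en-2-yl)cyclopentan-1-ol, via bis-aluminium species 23 (not isolated)
Conditions: Me3Al (3 equiv), Cp2ZrCl2 (1 equiv), ClCH2CH2Cl, rt; evaporate; then 2 (1.5 equiv), Pd2(dba)3 (2.5 mol%), P(2-furyl)3 (10 mol%), ZnCl2 (30 mol%), THF, 0 °C → rt, dark; aq. NaHCO3
Reagents that add atoms: trimethylaluminium, C[Al](C)C
Why: syn-methylalumination sets the 13E alkene, and the Negishi coupling takes place at C–I only (oxidative addition of zerovalent palladium to C–I is much faster than to C–Br), so the E-bromodiene terminus survives as the handle for the final union.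

Step 15
Reactants: 13 (3E,5E,7E,9E)-6,10,14-trimethylpentadeca-3,5,7,9,13-pentaen-1-yne; 24 (1S,2R,3S)-2-[(1E,3E,5E,7E,9E)-10-bromo-3,7-dimethyldeca-1,3,5,7,9-pentaen-1-yl]-1-methyl-3-(prop-1-en-2-yl)cyclopentan-1-ol
Product: 27 (1S,2R,3S)-2-[(1E,3E,5E,7E,9E,11E,13E,15E,17E,19E)-3,7,12,16,20,24-hexamethylpentacosa-1,3,5,7,9,11,13,15,17,19,23-undecaen-1-yl]-1-methyl-3-(prop-1-en-2-yl)cyclopentan-1-ol, via alkenylalane 25 (not isolated), via aluminium alkoxide 26 (not isolated)
Conditions: 13 (1.2 equiv), Me3Al (2 equiv), Cp2ZrCl2 (1 equiv), ClCH2CH2Cl, rt, then evaporate and take up in THF; separately 24, Me3Al (1.0 equiv), THF, 0 °C; combine, Pd2(dba)3 (2.5 mol%), P(2-furyl)3 (10 mol%), ZnCl2 (30 mol%), THF/DMF, rt, dark, argon; aq. NaHCO3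
Reagents that add atoms: trimethylaluminium, C[Al](C)C
Why: Me–Al adds syn across the terminal C13'≡C14' alkyne of 13 under Cp2ZrCl2 catalysis, methyl to the internal and aluminium to the terminal carbon, to give the E-alkenylalane 25, which transfers its alkenyl group via zinc to the alkenylpalladium bromide formed by oxidative addition of zerovalent palladium into the C15'–Br bond of 26; reductive elimination then forms the C14'–C15' bond with retention at both alkenes. The closest known reaction type is the one-pot zirconium-catalysed carboalumination / palladium-catalysed alkenyl–alkenyl Negishi coupling used for conjugated polyenes of the retinoid and carotenoid class. No ring is closed and no stereocentre is created; the new stereochemical element is the 13'E trisubstituted alkene, fixed by the syn-carbometalation, while the 15E geometry is carried in by the bromide. The step needs reaction at the alkyne only, which the inertness of conjugated, isolated and 1,1-disubstituted alkenes to Me3Al/Cp2ZrCl2 at room temperature secures. It also needs an alane that is not protonated, which premetalation of the hydroxyl of 24 to the O–AlMe2 alkoxide 26 secures. One operation should thus deliver the last methyl branch, the last trisubstituted alkene and the complete C40 chain, and aqueous work-up frees the tertiary alcohol.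

**Compound list**

1 | acetylene | C#C | starting material
2 | (E)-1-bromo-2-iodoethene | Br/C=C/I | intermediate
3 | ethynyltrimethylsilane | C#C[Si](C)(C)C | starting material
4 | [(trimethylsilyl)ethynyl]zinc bromide (not isolated) | C[Si](C)(C)C#C[Zn]Br | intermediate
5 | [(3E)-4-bromobut-3-en-1-yn-1-yl]trimethylsilane | C[Si](C)(C)C#C/C=C/Br | intermediate
6 | 5-bromo-2-methylpent-2-ene | CC(C)=CCCBr | starting material
7 | 6-methylhept-5-en-1-yne | C#CCCC=C(C)C | intermediate
8 | [(1E)-2,6-dimethylhepta-1,5-dien-1-yl]dimethylalane (not isolated) | C[Al](C)/C=C(\C)CCC=C(C)C | intermediate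
9 | trimethyl[(3E,5E)-6,10-dimethylundeca-3,5,9-trien-1-yn-1-yl]silane | C[Si](C)(C)C#C/C=C/C=C(\C)CCC=C(C)C | intermediate
10 | (3E,5E)-6,10-dimethylundeca-3,5,9-trien-1-yne | C#C/C=C/C=C(\C)CCC=C(C)C | intermediate
11 | dimethyl[(1E,3E,5E)-2,6,10-trimethylundeca-1,3,5,9-tetraen-1-yl]alane (not isolated) | C[Al](C)/C=C(C)/C=C/C=C(\C)CCC=C(C)C | intermediate
12 | trimethyl[(3E,5E,7E,9E)-6,10,14-trimethylpentadeca-3,5,7,9,13-pentaen-1-yn-1-yl]silane | C[Si](C)(C)C#C/C=C/C=C(C)/C=C/C=C(\C)CCC=C(C)C | intermediate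
13 | (3E,5E,7E,9E)-6,10,14-trimethylpentadeca-3,5,7,9,13-pentaen-1-yne | C#C/C=C/C=C(C)/C=C/C=C(\C)CCC=C(C)C | intermediate
14 | (S)-(−)-limonene, (4S)-1-methyl-4-(prop-1-en-2-yl)cyclohex-1-ene | CC1=CC[C@H](CC1)C(C)=C | starting material
15 | (4S)-1-methyl-4-(prop-1-en-2-yl)-7,8,9-trioxabicyclo[4.2.1]nonane (secondary ozonide, bridgehead configuration not defined; not isolated) | C=C(C)[C@H]1CCC2(C)OOC(C1)O2 | intermediate
16 | (3S)-6-oxo-3-(prop-1-en-2-yl)heptanal | O=CC[C@H](CCC(C)=O)C(C)=C | intermediate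
17 | (1R,2S,5S)-2-hydroxy-2-methyl-5-(prop-1-en-2-yl)cyclopentane-1-carbaldehyde | C=C(C)[C@H]1CC[C@](C)(O)[C@@H]1C=O | intermediate
18 | (1S,2S,3S)-2-[(E)-2-iodoethenyl]-1-methyl-3-(prop-1-en-2-yl)cyclopentan-1-ol | C=C(C)[C@H]1CC[C@](C)(O)[C@@H]1/C=C/I | intermediate
19 | (1S,2R,3S)-2-[(1E)-but-1-en-3-yn-1-yl]-1-methyl-3-(prop-1-en-2-yl)cyclopentan-1-ol | C=C(C)[C@H]1CC[C@](C)(O)[C@@H]1/C=C/C#C | intermediate
20 | dimethylaluminium alkoxide of the (1E,3E)-4-(dimethylalumanyl)-3-methylbuta-1,3-dien-1-yl cyclopentanol derived from 19 (not isolated) | C=C(C)[C@H]1CC[C@](C)(O[Al](C)C)[C@@H]1/C=C/C(C)=C/[Al](C)C | intermediate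
21 | (1S,2R,3S)-1-methyl-2-[(1E,3E,5E)-3-methyl-8-(trimethylsilyl)octa-1,3,5-trien-7-yn-1-yl]-3-(prop-1-en-2-yl)cyclopentan-1-ol | C=C(C)[C@H]1CC[C@](C)(O)[C@@H]1/C=C/C(C)=C/C=C/C#C[Si](C)(C)C | intermediate
22 | (1S,2R,3S)-1-methyl-2-[(1E,3E,5E)-3-methylocta-1,3,5-trien-7-yn-1-yl]-3-(prop-1-en-2-yl)cyclopentan-1-ol | C=C(C)[C@H]1CC[C@](C)(O)[C@@H]1/C=C/C(C)=C/C=C/C#C | intermediate
23 | dimethylaluminium alkoxide of the (1E,3E,5E,7E)-8-(dimethylalumanyl)-3,7-dimethylocta-1,3,5,7-tetraen-1-yl cyclopentanol derived from 22 (not isolated) | C=C(C)[C@H]1CC[C@](C)(O[Al](C)C)[C@@H]1/C=C/C(C)=C/C=C/C(C)=C/[Al](C)C | intermediate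
24 | (1S,2R,3S)-2-[(1E,3E,5E,7E,9E)-10-bromo-3,7-dimethyldeca-1,3,5,7,9-pentaen-1-yl]-1-methyl-3-(prop-1-en-2-yl)cyclopentan-1-ol | C=C(C)[C@H]1CC[C@](C)(O)[C@@H]1/C=C/C(C)=C/C=C/C(C)=C/C=C/Br | intermediate
25 | dimethyl[(1E,3E,5E,7E,9E)-2,6,10,14-tetramethylpentadeca-1,3,5,7,9,13-hexaen-1-yl]alane (not isolated) | C[Al](C)/C=C(C)/C=C/C=C(C)/C=C/C=C(\C)CCC=C(C)C | intermediate
26 | dimethylaluminium alkoxide of bromide 24 (not isolated) | C=C(C)[C@H]1CC[C@](C)(O[Al](C)C)[C@@H]1/C=C/C(C)=C/C=C/C(C)=C/C=C/Br | intermediate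
27 | (1S,2R,3S)-2-[(1E,3E,5E,7E,9E,11E,13E,15E,17E,19E)-3,7,12,16,20,24-hexamethylpentacosa-1,3,5,7,9,11,13,15,17,19,23-undecaen-1-yl]-1-methyl-3-(prop-1-en-2-yl)cyclopentan-1-ol | C=C(C)[C@H]1CC[C@](C)(O)[C@@H]1/C=C/C(C)=C/C=C/C(C)=C/C=C/C=C(C)/C=C/C=C(C)/C=C/C=C(\C)CCC=C(C)C | target

**Step count and risks**

Total steps: 15. Longest linear sequence: 8 (steps 8 to 15, from (S)-limonene).

Steps most likely to fail:

Step 9. The tertiary aldol may dehydrate to the conjugated enal, the ketone may act as donor toward the aldehyde, or the facial selectivity at the ketone may be poor. The fallback sets out from keto aldehyde 16 and comes back at hydroxy aldehyde 17. The dehydrative aldol condensation (piperidine, AcOH, benzene, reflux) would give (5R)-2-methyl-5-(prop-1-en-2-yl)cyclopent-1-ene-1-carbaldehyde F1. Weitz–Scheffer epoxidation (H2O2, NaOH, MeOH, 0 °C), chemoselective for the electron-poor alkene and directed to the face anti to the isopropenyl group, would give (1R,2R,5S)-5-methyl-2-(prop-1-en-2-yl)-6-oxabicyclo[3.1.0]hexane-1-carbaldehyde F2. Reductive cleavage of the Cα–O bond (SmI2, THF/MeOH, −90 °C) with thermodynamic protonation of the enolate would return 17, the carbinol configuration now being fixed by the face of epoxidation.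

Step 15. The alane may be lost by protonolysis or Lewis-acid-induced degradation of the polyene before a slow cross-coupling, and alkene geometry may scramble in the one-pot mixture. The fallback separates carbometalation from coupling and uses a Stille reaction of isolated partners; it sets out from tetraenyne 13 and comes back at target 27. Methylalumination of 13 as in step 15 followed by I2 (THF, −30 °C) would give (1E,3E,5E,7E,9E)-1-iodo-2,6,10,14-tetramethylpentadeca-1,3,5,7,9,13-hexaene F3, which can be purified. Iodine–lithium exchange (t-BuLi, Et2O, −78 °C) and Bu3SnCl would give tributyl[(1E,3E,5E,7E,9E)-2,6,10,14-tetramethylpentadeca-1,3,5,7,9,13-hexaen-1-yl]stannane F4. Stille coupling of F4 with bromide 24 (Pd2(dba)3, AsPh3, NMP, 40 °C, dark), which tolerates the free hydroxyl, would give 27.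

Step 10. The β-hydroxy aldehyde may undergo retro-aldol opening or dehydration under the Lewis-acidic chromium salts, and addition to the hindered aldehyde may be sluggish. The fallback sets out from hydroxy aldehyde 17, bypasses iodide 18 and comes back at enyne 19. Silylation (Et3SiOTf, 2,6-lutidine, CH2Cl2, −78 °C) would give (1R,2S,5S)-2-methyl-5-(prop-1-en-2-yl)-2-[(triethylsilyl)oxy]cyclopentane-1-carbaldehyde F5. Horner–Wadsworth–Emmons olefination with the lithium anion of diethyl [3-(trimethylsilyl)prop-2-yn-1-yl]phosphonate (LiN(SiMe3)2, THF, −78 → 0 °C) would give triethyl{[(1S,2R,3S)-1-methyl-3-(prop-1-en-2-yl)-2-[(1E)-4-(trimethylsilyl)but-1-en-3-yn-1-yl]cyclopentyl]oxy}silane F6. Tetrabutylammonium fluoride (THF, rt) would remove both silyl groups to give 19.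

**Further compounds**

F1 | step 9 | (5R)-2-methyl-5-(prop-1-en-2-yl)cyclopent-1-ene-1-carbaldehyde | C=C(C)[C@H]1CCC(C)=C1C=O
F2 | step 9 | (1R,2R,5S)-5-methyl-2-(prop-1-en-2-yl)-6-oxabicyclo[3.1.0]hexane-1-carbaldehyde (oxirane anti to isopropenyl) | C=C(C)[C@H]1CC[C@]2(C)O[C@]12C=O
F3 | step 15 | (1E,3E,5E,7E,9E)-1-iodo-2,6,10,14-tetramethylpentadeca-1,3,5,7,9,13-hexaene | I/C=C(C)/C=C/C=C(C)/C=C/C=C(\C)CCC=C(C)C
F4 | step 15 | tributyl[(1E,3E,5E,7E,9E)-2,6,10,14-tetramethylpentadeca-1,3,5,7,9,13-hexaen-1-yl]stannane | CCCC[Sn](CCCC)(CCCC)/C=C(C)/C=C/C=C(C)/C=C/C=C(\C)CCC=C(C)C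
F5 | step 10 | (1R,2S,5S)-2-methyl-5-(prop-1-en-2-yl)-2-[(triethylsilyl)oxy]cyclopentane-1-carbaldehyde | C=C(C)[C@H]1CC[C@](C)(O[Si](CC)(CC)CC)[C@@H]1C=O
F6 | step 10 | triethyl{[(1S,2R,3S)-1-methyl-3-(prop-1-en-2-yl)-2-[(1E)-4-(trimethylsilyl)but-1-en-3-yn-1-yl]cyclopentyl]oxy}silane | C=C(C)[C@H]1CC[C@](C)(O[Si](CC)(CC)CC)[C@@H]1/C=C/C#C[Si](C)(C)C
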